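**Strategy.** Ring B is a 2,4-dihydroxybenzoate in which the ester-bearing C1 and the arm-bearing C6 are neighbours. These two carbons are taken from the triple bond of an alk-2-ynoate, while C2–C5 and the oxygens on C2 and C4 come from an acetoacetate-derived bis(silyloxy)diene. One Diels–Alder/aromatization therefore builds ring B with its crowded ester to the inner (R)-3-hydroxybutanoate already in place. The dienophile is that ester of a but-2-ynoic acid whose C4 carries a 1,3-dithiane (the masked arm ketone) and an (R)-2-benzyloxypropyl group. Ring A is made by the same benzannulation on a simpler ynoate. The halves are joined by esterification, then unveiled by dithiane hydrolysis and one hydrogenolysis.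

Key step: step 10

Assumption: the enol ether geometry of 16, 17 and 18 and the configuration of the transient ketal carbon in cycloadducts 19 and 30 do not affect the products and are left undefined.
Remark: in both resorcylate rings C1 carries the ester carbonyl, C2 and C4 the oxygens and C6 the side chain; 6, 12 and 24 are taken as catalogue chemicals.

Step 1
Reactants: 1 1,3-dithiane; 2 (R)-propylene oxide
Product: 4 (2R)-1-(1,3-dithian-2-yl)propan-2-ol, via 2-lithio-1,3-dithiane 3 (not isolated)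
Conditions: n-BuLi, THF, −30 °C; then 2, −30 → 0 °C; H2O quench
Reagents that add atoms: none
Why: Corey–Seebach alkylation in which the lithiated dithiane should open the epoxide by SN2 attack at the unsubstituted carbon, so the (R) centre of 2 is carried over untouched and becomes the arm carbinol.

Step 2
Reactants: 4 (2R)-1-(1,3-dithian-2-yl)propan-2-ol
Product: 5 2-[(2R)-2-(benzyloxy)propyl]-1,3-dithiane
Conditions: NaH, BnBr, Bu4NI (cat.), THF/DMF, 0 °C → rt
Reagents that add atoms: benzyl bromide, BrCc1ccccc1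
Why: Williamson etherification of the sodium alkoxide, a benzyl ether being chosen for the arm because it withstands organolithiums and leaves in the final hydrogenolysis with every other protecting group.

Step 3
Reactants: 5 2-[(2R)-2-(benzyloxy)propyl]-1,3-dithiane; 6 3-bromo-1-(trimethylsilyl)prop-1-yne
Product: 8 (3-{2-[(2R)-2-(benzyloxy)propyl]-1,3-dithian-2-yl}prop-1-yn-1-yl)trimethylsilane, via 2-lithio-2-[(2R)-2-(benzyloxy)propyl]-1,3-dithiane 7 (not isolated)
Conditions: t-BuLi, THF/HMPA (10:1), −78 °C; then 6, −78 → −40 °C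
Reagents that add atoms: none
Why: Second Corey–Seebach alkylation, in which deprotonation at −78 °C should keep the β-benzyloxy carbanion from eliminating and the silyl cap on the propargylic bromide removes the acidic alkyne hydrogen and disfavours SN2′ attack, so SN2 substitution gives the quaternary dithiane.

Step 4
Reactants: 8 (3-{2-[(2R)-2-(benzyloxy)propyl]-1,3-dithian-2-yl}prop-1-yn-1-yl)trimethylsilane
Product: 9 2-[(2R)-2-(benzyloxy)propyl]-2-(prop-2-yn-1-yl)-1,3-dithiane
Conditions: K2CO3 (0.2 equiv), MeOH, rt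
Reagents that add atoms: none
Why: Base-catalysed methanolysis of the C(sp)–Si bond (protodesilylation) should free the terminal alkyne without touching the dithiane or the benzyl ether.

Step 5
Reactants: 9 2-[(2R)-2-(benzyloxy)propyl]-2-(prop-2-yn-1-yl)-1,3-dithiane
Product: 11 4-{2-[(2R)-2-(benzyloxy)propyl]-1,3-dithian-2-yl}but-2-ynoic acid, via lithium acetylide 10 (not isolated)
Conditions: n-BuLi, THF, −78 °C; CO2 (g), −78 → 0 °C; 1 M HCl
Reagents that add atoms: carbon dioxide, O=C=O
Why: Carboxylation of a lithium acetylide, the terminal alkyne being by far the most acidic site because the dithiane carbon is quaternary.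

Step 6
Reactants: 12 sodium (R)-3-hydroxybutanoate
Product: 13 allyl (R)-3-hydroxybutanoate
Conditions: allyl bromide, NaI (cat.), DMF, rt
Reagents that add atoms: allyl bromide, C=CCBr
Why: SN2 O-alkylation of the carboxylate, which leaves the stereocentre and the free hydroxyl alone and installs an ester that can later be cleaved under neutral conditions.

Step 7
Reactants: 11 4-{2-[(2R)-2-(benzyloxy)propyl]-1,3-dithian-2-yl}but-2-ynoic acid; 13 allyl (R)-3-hydroxybutanoate
Product: 14 allyl (3R)-3-[(4-{2-[(2R)-2-(benzyloxy)propyl]-1,3-dithian-2-yl}but-2-ynoyl)oxy]butanoate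
Conditions: DCC, DMAP (0.1 equiv), CH2Cl2, −20 → 0 °C
Reagents that add atoms: none
Why: Steglich esterification in which the unhindered ynoic acid acylates the secondary hydroxyl with retention at carbon, low temperature and little DMAP suppressing conjugate addition and alkyne-to-allene isomerization.

Step 8
Reactants: 15 methyl acetoacetate
Product: 16 methyl 3-(trimethylsilyloxy)but-2-enoate
Conditions: TMSCl, Et3N, hexane, rt
Reagents that add atoms: chlorotrimethylsilane, C[Si](C)(C)Cl
Why: Standard O-silylation of the β-keto ester enol to the silyl enol ether.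

Step 9
Reactants: 16 methyl 3-(trimethylsilyloxy)but-2-enoate
Product: 18 1-methoxy-1,3-bis(trimethylsilyloxy)buta-1,3-diene, via lithium dienolate 17 (not isolated)
Conditions: LiN(iPr)2 (commercial solution), THF, −78 °C; TMSCl, −78 °C → rt; distillation
Reagents that add atoms: chlorotrimethylsilane, C[Si](C)(C)Cl
Why: γ-Deprotonation gives the extended ester enolate, whose O-silylation should furnish the bis(silyloxy)diene by the standard two-stage preparation.

Step 10
Reactants: 14 allyl (3R)-3-[(4-{2-[(2R)-2-(benzyloxy)propyl]-1,3-dithian-2-yl}but-2-ynoyl)oxy]butanoate; 18 1-methoxy-1,3-bis(trimethylsilyloxy)buta-1,3-diene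
Product: 21 allyl (3R)-3-{[2,4-dihydroxy-6-({2-[(2R)-2-(benzyloxy)propyl]-1,3-dithian-2-yl}methyl)benzoyl]oxy}butanoate, via cyclohexa-1,4-diene cycloadduct 19 (not isolated), via aryl trimethylsilyl ether 20 (not isolated)
Conditions: 18 (3 equiv), PhMe (ca. 2 M), sealed tube, 125 °C; then PPTS (cat.), MeOH, rt
Reagents that add atoms: none
Why: Thermal normal-demand [4+2] cycloaddition of the electron-rich diene 18 to the electron-poor triple bond of 14 (concerted but asynchronous) should give 1,4-cyclohexadiene 19, whose ketal carbon then loses methoxytrimethylsilane and enolizes to arene 20 before methanolysis of the remaining aryl silyl ether gives 21. The closest known reaction type is the Diels–Alder benzannulation of alk-2-ynoates with 1-alkoxy-1,3-bis(silyloxy)buta-1,3-dienes to 6-substituted 2,4-dihydroxybenzoates. Ring B is the only ring formed, and it is closed by the intermolecular cycloaddition itself, which makes C1–C2 and C5–C6 in one operation, followed by eliminative aromatization. No lasting stereocentre is created, since the ketal carbon of 19 is lost on aromatization and both (R) carbinol centres lie outside the reacting atoms. Regioselectivity is the selectivity required and the diene secures it: its unsubstituted CH2 terminus has the largest HOMO coefficient and joins the ynoate β-carbon, which places the ketal-derived C2 hydroxyl beside the ester-bearing C1 and the arm on C6. The dithiane keeps the arm ketone masked so that the CH2 between alkyne and thioketal cannot slide into conjugation, and the crowded aryl ester, hard to make by acylating a β-hydroxy ester, is already in place from step 7.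

Step 11
Reactants: 21 allyl (3R)-3-{[2,4-dihydroxy-6-({2-[(2R)-2-(benzyloxy)propyl]-1,3-dithian-2-yl}methyl)benzoyl]oxy}butanoate
Product: 22 allyl (3R)-3-{[2,4-bis(benzyloxy)-6-({2-[(2R)-2-(benzyloxy)propyl]-1,3-dithian-2-yl}methyl)benzoyl]oxy}butanoate
Conditions: BnBr (2.5 equiv), K2CO3, Bu4NI (cat.), DMF, rt → 40 °C
Reagents that add atoms: benzyl bromide, BrCc1ccccc1
Why: Williamson O-benzylation of both phenols, carbonate being basic enough for phenols (the hydrogen-bonded C2 hydroxyl on mild warming) but too weak to trigger E1cB loss of the benzoate from the β-acyloxy ester.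

Step 12
Reactants: 22 allyl (3R)-3-{[2,4-bis(benzyloxy)-6-({2-[(2R)-2-(benzyloxy)propyl]-1,3-dithian-2-yl}methyl)benzoyl]oxy}butanoate
Product: 23 (3R)-3-{[2,4-bis(benzyloxy)-6-({2-[(2R)-2-(benzyloxy)propyl]-1,3-dithian-2-yl}methyl)benzoyl]oxy}butanoic acid
Conditions: Pd(PPh3)4 (5 mol %), morpholine (3 equiv), THF, rt; 1 M HCl wash
Reagents that add atoms: none
Why: Tsuji–Trost deallylation in which zerovalent palladium ionizes the allyl ester and morpholine traps the allyl fragment, a neutral cleavage that should spare the crowded aryl ester, the benzyl ethers and the dithiane, whose thioether sulfurs bind too weakly to displace the phosphines.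

Step 13
Reactants: 24 (R)-pent-4-yn-2-ol
Product: 25 tert-butyldimethyl[(2R)-pent-4-yn-2-yloxy]silane
Conditions: TBSCl, imidazole, DMF, rt
Reagents that add atoms: tert-butyldimethylsilyl chloride, CC(C)(C)[Si](C)(C)Cl
Why: Standard silylation, the silyl ether being the one group of the ring A half that must later be removed beside benzyl ethers and a benzyl ester.

Step 14
Reactants: 25 tert-butyldimethyl[(2R)-pent-4-yn-2-yloxy]silane
Product: 27 (5R)-5-(tert-butyldimethylsilyloxy)hex-2-ynoic acid, via lithium acetylide 26 (not isolated)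
Conditions: n-BuLi, THF, −78 °C; CO2 (g), −78 → 0 °C; cold 0.5 M HCl to pH 3
Reagents that add atoms: carbon dioxide, O=C=O
Why: Acetylide carboxylation as in step 5, brief cold acidification freeing the acid without cleaving the secondary silyl ether.

Step 15
Reactants: 12 sodium (R)-3-hydroxybutanoate
Product: 28 benzyl (R)-3-hydroxybutanoate
Conditions: BnBr, NaI (cat.), DMF, rt
Reagents that add atoms: benzyl bromide, BrCc1ccccc1
Why: SN2 O-alkylation of the carboxylate, giving the terminal acid as a benzyl ester that falls in the last hydrogenolysis.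

Step 16
Reactants: 27 (5R)-5-(tert-butyldimethylsilyloxy)hex-2-ynoic acid; 28 benzyl (R)-3-hydroxybutanoate
Product: 29 benzyl (3R)-3-{[(5R)-5-(tert-butyldimethylsilyloxy)hex-2-ynoyl]oxy}butanoate
Conditions: DCC, DMAP (0.1 equiv), CH2Cl2, −20 → 0 °C
Reagents that add atoms: none
Why: Steglich esterification of an unhindered ynoic acid with retention at the carbinol carbon, as in step 7.

Step 17
Reactants: 29 benzyl (3R)-3-{[(5R)-5-(tert-butyldimethylsilyloxy)hex-2-ynoyl]oxy}butanoate; 18 1-methoxy-1,3-bis(trimethylsilyloxy)buta-1,3-diene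
Product: 32 benzyl (3R)-3-({2,4-dihydroxy-6-[(2R)-2-(tert-butyldimethylsilyloxy)propyl]benzoyl}oxy)butanoate, via cyclohexa-1,4-diene cycloadduct 30 (not isolated), via aryl trimethylsilyl ether 31 (not isolated)
Conditions: 18 (3 equiv), PhMe (ca. 2 M), sealed tube, 125 °C; then PPTS (cat.), MeOH, rt, short contact
Reagents that add atoms: none
Why: The same ynoate/bis(silyloxy)diene Diels–Alder benzannulation as in step 10 on a simpler dienophile, the diene CH2 terminus bonding to the β-carbon, loss of methoxytrimethylsilane aromatizing ring A, and brief methanolysis removing only the aryl trimethylsilyl group while the secondary TBS ether stays.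

Step 18
Reactants: 32 benzyl (3R)-3-({2,4-dihydroxy-6-[(2R)-2-(tert-butyldimethylsilyloxy)propyl]benzoyl}oxy)butanoate
Product: 33 benzyl (3R)-3-({2,4-bis(benzyloxy)-6-[(2R)-2-(tert-butyldimethylsilyloxy)propyl]benzoyl}oxy)butanoate
Conditions: BnBr (2.5 equiv), K2CO3, Bu4NI (cat.), DMF, rt → 40 °C
Reagents that add atoms: benzyl bromide, BrCc1ccccc1
Why: Williamson O-benzylation of both phenols under the conditions of step 11.

Step 19
Reactants: 33 benzyl (3R)-3-({2,4-bis(benzyloxy)-6-[(2R)-2-(tert-butyldimethylsilyloxy)propyl]benzoyl}oxy)butanoate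
Product: 34 benzyl (3R)-3-({2,4-bis(benzyloxy)-6-[(2R)-2-hydroxypropyl]benzoyl}oxy)butanoate
Conditions: HF·pyridine, pyridine, THF, 0 °C → rt; used at once
Reagents that add atoms: none
Why: Fluoride-mediated desilylation under buffered, weakly acidic conditions, chosen so that no alkoxide forms that could lactonize onto the neighbouring 2,6-disubstituted benzoate.

Step 20
Reactants: 23 (3R)-3-{[2,4-bis(benzyloxy)-6-({2-[(2R)-2-(benzyloxy)propyl]-1,3-dithian-2-yl}methyl)benzoyl]oxy}butanoic acid; 34 benzyl (3R)-3-({2,4-bis(benzyloxy)-6-[(2R)-2-hydroxypropyl]benzoyl}oxy)butanoate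
Product: 35 (2R)-1-[3,5-bis(benzyloxy)-2-({[(2R)-4-(benzyloxy)-4-oxobutan-2-yl]oxy}carbonyl)phenyl]propan-2-yl (3R)-3-{[2,4-bis(benzyloxy)-6-({2-[(2R)-2-(benzyloxy)propyl]-1,3-dithian-2-yl}methyl)benzoyl]oxy}butanoate
Conditions: DCC, DMAP (0.2 equiv), CH2Cl2, 0 °C → rt
Reagents that add atoms: none
Why: Steglich esterification joins the halves with retention at the carbinol carbon, catalytic DMAP at low temperature keeping E1cB loss of the β-benzoate from the activated acid slow relative to acyl transfer.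

Step 21
Reactants: 35 the fully protected dithiane seco-ester of step 20
Product: 36 (2R)-1-[3,5-bis(benzyloxy)-2-({[(2R)-4-(benzyloxy)-4-oxobutan-2-yl]oxy}carbonyl)phenyl]propan-2-yl (3R)-3-({2,4-bis(benzyloxy)-6-[(4R)-4-(benzyloxy)-2-oxopentyl]benzoyl}oxy)butanoate
Conditions: MeI (excess), CaCO3, MeCN/H2O (9:1), 45 °C
Reagents that add atoms: water, O
Why: Alkylative dithiane hydrolysis in which S-methylation turns sulfur into a leaving group and water delivers the ketone oxygen, with no oxidant or halogen source to attack the electron-rich benzyloxyarenes and with CaCO3 buffering the HI so that the β-benzyloxy ketone should not eliminate.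

Step 22
Reactants: 36 the hexabenzyl ketone of step 21
Product: 37 Hansforester I
Conditions: H2 (1 atm), Pd(OH)2/C, EtOAc/EtOH, rt
Reagents that add atoms: none
Why: Catalytic hydrogenolysis, possible once sulfur is gone, should cleave the four aryl benzyl ethers, the secondary benzyl ether and the benzyl ester in one neutral operation while leaving the aliphatic ketone, the three ester links and all four (R) centres untouched.

**Compound list**

1 | 1,3-dithiane | C1CSCSC1 | starting material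
2 | (R)-propylene oxide | C[C@@H]1CO1 | starting material
3 | 2-lithio-1,3-dithiane | [Li]C1SCCCS1 | intermediate
4 | (2R)-1-(1,3-dithian-2-yl)propan-2-ol | C[C@@H](O)CC1SCCCS1 | intermediate
5 | 2-[(2R)-2-(benzyloxy)propyl]-1,3-dithiane | C[C@@H](OCc1ccccc1)CC1SCCCS1 | intermediate
6 | 3-bromo-1-(trimethylsilyl)prop-1-yne | C[Si](C)(C)C#CCBr | starting material
7 | 2-lithio-2-[(2R)-2-(benzyloxy)propyl]-1,3-dithiane | C[C@@H](OCc1ccccc1)CC1([Li])SCCCS1 | intermediate
8 | (3-{2-[(2R)-2-(benzyloxy)propyl]-1,3-dithian-2-yl}prop-1-yn-1-yl)trimethylsilane | C[C@@H](OCc1ccccc1)CC1(CC#C[Si](C)(C)C)SCCCS1 | intermediate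
9 | 2-[(2R)-2-(benzyloxy)propyl]-2-(prop-2-yn-1-yl)-1,3-dithiane | C[C@@H](OCc1ccccc1)CC1(CC#C)SCCCS1 | intermediate
10 | lithium acetylide of 9 | C[C@@H](OCc1ccccc1)CC1(CC#C[Li])SCCCS1 | intermediate
11 | 4-{2-[(2R)-2-(benzyloxy)propyl]-1,3-dithian-2-yl}but-2-ynoic acid | C[C@@H](OCc1ccccc1)CC1(CC#CC(=O)O)SCCCS1 | intermediate
12 | sodium (R)-3-hydroxybutanoate | C[C@@H](O)CC(=O)[O-].[Na+] | starting material
13 | allyl (R)-3-hydroxybutanoate | C[C@@H](O)CC(=O)OCC=C | intermediate
14 | allyl (3R)-3-[(4-{2-[(2R)-2-(benzyloxy)propyl]-1,3-dithian-2-yl}but-2-ynoyl)oxy]butanoate | C=CCOC(=O)C[C@@H](C)OC(=O)C#CCC1(C[C@@H](C)OCc2ccccc2)SCCCS1 | intermediate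
15 | methyl acetoacetate | CC(=O)CC(=O)OC | starting material
16 | methyl 3-(trimethylsilyloxy)but-2-enoate | COC(=O)C=C(C)O[Si](C)(C)C | intermediate
17 | lithium dienolate of 16 (γ-deprotonated) | [Li]OC(OC)=CC(=C)O[Si](C)(C)C | intermediate
18 | 1-methoxy-1,3-bis(trimethylsilyloxy)buta-1,3-diene | COC(O[Si](C)(C)C)=CC(=C)O[Si](C)(C)C | intermediate
19 | cycloadduct: allyl (3R)-3-{[6-methoxy-4,6-bis(trimethylsilyloxy)-2-({2-[(2R)-2-(benzyloxy)propyl]-1,3-dithian-2-yl}methyl)cyclohexa-1,4-diene-1-carbonyl]oxy}butanoate | C=CCOC(=O)C[C@@H](C)OC(=O)C1=C(CC2(C[C@@H](C)OCc3ccccc3)SCCCS2)CC(O[Si](C)(C)C)=CC1(OC)O[Si](C)(C)C | intermediate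
20 | allyl (3R)-3-{[2-hydroxy-4-(trimethylsilyloxy)-6-({2-[(2R)-2-(benzyloxy)propyl]-1,3-dithian-2-yl}methyl)benzoyl]oxy}butanoate | C=CCOC(=O)C[C@@H](C)OC(=O)c1c(O)cc(O[Si](C)(C)C)cc1CC1(C[C@@H](C)OCc2ccccc2)SCCCS1 | intermediate
21 | allyl (3R)-3-{[2,4-dihydroxy-6-({2-[(2R)-2-(benzyloxy)propyl]-1,3-dithian-2-yl}methyl)benzoyl]oxy}butanoate | C=CCOC(=O)C[C@@H](C)OC(=O)c1c(O)cc(O)cc1CC1(C[C@@H](C)OCc2ccccc2)SCCCS1 | intermediate
22 | allyl (3R)-3-{[2,4-bis(benzyloxy)-6-({2-[(2R)-2-(benzyloxy)propyl]-1,3-dithian-2-yl}methyl)benzoyl]oxy}butanoate | C=CCOC(=O)C[C@@H](C)OC(=O)c1c(OCc2ccccc2)cc(OCc2ccccc2)cc1CC1(C[C@@H](C)OCc2ccccc2)SCCCS1 | intermediate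
23 | (3R)-3-{[2,4-bis(benzyloxy)-6-({2-[(2R)-2-(benzyloxy)propyl]-1,3-dithian-2-yl}methyl)benzoyl]oxy}butanoic acid | OC(=O)C[C@@H](C)OC(=O)c1c(OCc2ccccc2)cc(OCc2ccccc2)cc1CC1(C[C@@H](C)OCc2ccccc2)SCCCS1 | intermediate
24 | (R)-pent-4-yn-2-ol | C#CC[C@@H](C)O | starting material
25 | tert-butyldimethyl[(2R)-pent-4-yn-2-yloxy]silane | C#CC[C@@H](C)O[Si](C)(C)C(C)(C)C | intermediate
26 | lithium acetylide of 25 | [Li]C#CC[C@@H](C)O[Si](C)(C)C(C)(C)C | intermediate
27 | (5R)-5-(tert-butyldimethylsilyloxy)hex-2-ynoic acid | OC(=O)C#CC[C@@H](C)O[Si](C)(C)C(C)(C)C | intermediate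
28 | benzyl (R)-3-hydroxybutanoate | C[C@@H](O)CC(=O)OCc1ccccc1 | intermediate
29 | benzyl (3R)-3-{[(5R)-5-(tert-butyldimethylsilyloxy)hex-2-ynoyl]oxy}butanoate | O=C(C[C@@H](C)OC(=O)C#CC[C@@H](C)O[Si](C)(C)C(C)(C)C)OCc1ccccc1 | intermediate
30 | cycloadduct: benzyl (3R)-3-({6-methoxy-4,6-bis(trimethylsilyloxy)-2-[(2R)-2-(tert-butyldimethylsilyloxy)propyl]cyclohexa-1,4-diene-1-carbonyl}oxy)butanoate | O=C(C[C@@H](C)OC(=O)C1=C(C[C@@H](C)O[Si](C)(C)C(C)(C)C)CC(O[Si](C)(C)C)=CC1(OC)O[Si](C)(C)C)OCc1ccccc1 | intermediate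
31 | benzyl (3R)-3-({2-hydroxy-4-(trimethylsilyloxy)-6-[(2R)-2-(tert-butyldimethylsilyloxy)propyl]benzoyl}oxy)butanoate | O=C(C[C@@H](C)OC(=O)c1c(O)cc(O[Si](C)(C)C)cc1C[C@@H](C)O[Si](C)(C)C(C)(C)C)OCc1ccccc1 | intermediate
32 | benzyl (3R)-3-({2,4-dihydroxy-6-[(2R)-2-(tert-butyldimethylsilyloxy)propyl]benzoyl}oxy)butanoate | O=C(C[C@@H](C)OC(=O)c1c(O)cc(O)cc1C[C@@H](C)O[Si](C)(C)C(C)(C)C)OCc1ccccc1 | intermediate
33 | benzyl (3R)-3-({2,4-bis(benzyloxy)-6-[(2R)-2-(tert-butyldimethylsilyloxy)propyl]benzoyl}oxy)butanoate | O=C(C[C@@H](C)OC(=O)c1c(OCc2ccccc2)cc(OCc2ccccc2)cc1C[C@@H](C)O[Si](C)(C)C(C)(C)C)OCc1ccccc1 | intermediate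
34 | benzyl (3R)-3-({2,4-bis(benzyloxy)-6-[(2R)-2-hydroxypropyl]benzoyl}oxy)butanoate | O=C(C[C@@H](C)OC(=O)c1c(OCc2ccccc2)cc(OCc2ccccc2)cc1C[C@@H](C)O)OCc1ccccc1 | intermediate
35 | (2R)-1-[3,5-bis(benzyloxy)-2-({[(2R)-4-(benzyloxy)-4-oxobutan-2-yl]oxy}carbonyl)phenyl]propan-2-yl (3R)-3-{[2,4-bis(benzyloxy)-6-({2-[(2R)-2-(benzyloxy)propyl]-1,3-dithian-2-yl}methyl)benzoyl]oxy}butanoate | C[C@H](Cc1cc(OCc2ccccc2)cc(OCc2ccccc2)c1C(=O)O[C@H](C)CC(=O)OCc1ccccc1)OC(=O)C[C@@H](C)OC(=O)c1c(OCc2ccccc2)cc(OCc2ccccc2)cc1CC1(C[C@@H](C)OCc2ccccc2)SCCCS1 | intermediate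
36 | (2R)-1-[3,5-bis(benzyloxy)-2-({[(2R)-4-(benzyloxy)-4-oxobutan-2-yl]oxy}carbonyl)phenyl]propan-2-yl (3R)-3-({2,4-bis(benzyloxy)-6-[(4R)-4-(benzyloxy)-2-oxopentyl]benzoyl}oxy)butanoate | C[C@H](Cc1cc(OCc2ccccc2)cc(OCc2ccccc2)c1C(=O)O[C@H](C)CC(=O)OCc1ccccc1)OC(=O)C[C@@H](C)OC(=O)c1c(OCc2ccccc2)cc(OCc2ccccc2)cc1CC(=O)C[C@@H](C)OCc1ccccc1 | intermediate
37 | Hansforester I | C[C@H](Cc1cc(O)cc(O)c1C(=O)O[C@H](C)CC(=O)O)OC(=O)C[C@@H](C)OC(=O)c1c(O)cc(O)cc1CC(=O)C[C@@H](C)O | target

**Totals**

Total step count: 22.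
Longest linear sequence: 12 steps (steps 1, 2, 3, 4, 5, 7, 10, 11, 12, 20, 21, 22).

**Three steps most likely to fail**

Step 10 (ring B benzannulation). The β-alkyl ynoate may cycloadd slowly, so that at the temperature required the diene is consumed by silyl migration and oligomerization and the β-acyloxy ester of 14 fragments by elimination of the ynoic acid before the ring is complete. The fallback sets out from 11 and comes back at 22. Acid 11 is esterified with allyl alcohol (DCC, DMAP) to allyl 4-{2-[(2R)-2-(benzyloxy)propyl]-1,3-dithian-2-yl}but-2-ynoate F1, a dienophile without the fragile β-acyloxy ester that tolerates longer heating with 18. The cycloaddition should pass through the cyclohexa-1,4-diene cycloadduct F2 and the aryl trimethylsilyl ether F3 to allyl 2,4-dihydroxy-6-({2-[(2R)-2-(benzyloxy)propyl]-1,3-dithian-2-yl}methyl)benzoate F4. O-Benzylation (BnBr, K2CO3, DMF) gives the bis(benzyl ether) F5, and Pd(PPh3)4/morpholine deallylation, which acts at the allyl group and is indifferent to crowding at the carbonyl, gives 2,4-bis(benzyloxy)-6-({2-[(2R)-2-(benzyloxy)propyl]-1,3-dithian-2-yl}methyl)benzoic acid F6. Mitsunobu esterification (PPh3, DIAD, PhMe, 0 °C) with allyl (S)-3-hydroxybutanoate F7 (from commercial ethyl (S)-3-hydroxybutanoate, allyl alcohol and Ti(OiPr)4) forms the crowded ester by SN2 displacement at the carbinol with inversion, (S) to (R), and delivers 22.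

Step 20 (union of the halves). Activation of the β-acyloxy acid 23 may be followed by base-assisted β-elimination of the ring B benzoate, and the free carbinol of 34 may lactonize onto its own ortho ester faster than it is acylated intermolecularly. The fallback sets out from 29 (with 23 and 18) and comes back at 35. Ynoate 29 is desilylated (HF·pyridine, THF) before any arene exists, giving benzyl (3R)-3-{[(5R)-5-hydroxyhex-2-ynoyl]oxy}butanoate F8, whose unhindered homopropargylic hydroxyl cannot close onto the linear ynoate. DCC/DMAP esterification with 23 gives the diester ynoate F9, that is 23 esterified at the C5 hydroxyl of F8. The ring A benzannulation with 18 is then run on F9 and should pass through the cycloadduct F10 and the aryl trimethylsilyl ether F11 to the ring A diphenol F12. O-Benzylation (BnBr, K2CO3, DMF) gives 35, so that a free hydroxypropyl group next to the aryl ester never occurs.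

Step 21 (late dithiane hydrolysis). S-Alkylation of the congested thioketal in the large intermediate may be slow, leaving time for loss of benzyl alcohol from the newly formed β-benzyloxy ketone or for enol-lactonization of that ketone onto the ortho ester. The fallback sets out from 22 (with 34) and comes back at 36. The dithiane is hydrolysed on the small intermediate 22 (MeI, CaCO3, aqueous MeCN), where more forcing treatment costs little, to allyl (3R)-3-({2,4-bis(benzyloxy)-6-[(4R)-4-(benzyloxy)-2-oxopentyl]benzoyl}oxy)butanoate F13. Deallylation with Pd(PPh3)4 and N-methylaniline, an allyl acceptor that does not condense with the ketone, gives (3R)-3-({2,4-bis(benzyloxy)-6-[(4R)-4-(benzyloxy)-2-oxopentyl]benzoyl}oxy)butanoic acid F14. DCC/DMAP esterification of F14 with 34 at 0 °C gives 36 directly.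

Further compounds
F1 | step 10 | allyl 4-{2-[(2R)-2-(benzyloxy)propyl]-1,3-dithian-2-yl}but-2-ynoate | C=CCOC(=O)C#CCC1(C[C@@H](C)OCc2ccccc2)SCCCS1
F2 | step 10 | cycloadduct: allyl 6-methoxy-4,6-bis(trimethylsilyloxy)-2-({2-[(2R)-2-(benzyloxy)propyl]-1,3-dithian-2-yl}methyl)cyclohexa-1,4-diene-1-carboxylate | C=CCOC(=O)C1=C(CC2(C[C@@H](C)OCc3ccccc3)SCCCS2)CC(O[Si](C)(C)C)=CC1(OC)O[Si](C)(C)C
F3 | step 10 | allyl 2-hydroxy-4-(trimethylsilyloxy)-6-({2-[(2R)-2-(benzyloxy)propyl]-1,3-dithian-2-yl}methyl)benzoate | C=CCOC(=O)c1c(O)cc(O[Si](C)(C)C)cc1CC1(C[C@@H](C)OCc2ccccc2)SCCCS1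
F4 | step 10 | allyl 2,4-dihydroxy-6-({2-[(2R)-2-(benzyloxy)propyl]-1,3-dithian-2-yl}methyl)benzoate | C=CCOC(=O)c1c(O)cc(O)cc1CC1(C[C@@H](C)OCc2ccccc2)SCCCS1
F5 | step 10 | allyl 2,4-bis(benzyloxy)-6-({2-[(2R)-2-(benzyloxy)propyl]-1,3-dithian-2-yl}methyl)benzoate | C=CCOC(=O)c1c(OCc2ccccc2)cc(OCc2ccccc2)cc1CC1(C[C@@H](C)OCc2ccccc2)SCCCS1
F6 | step 10 | 2,4-bis(benzyloxy)-6-({2-[(2R)-2-(benzyloxy)propyl]-1,3-dithian-2-yl}methyl)benzoic acid | OC(=O)c1c(OCc2ccccc2)cc(OCc2ccccc2)cc1CC1(C[C@@H](C)OCc2ccccc2)SCCCS1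
F7 | step 10 | allyl (S)-3-hydroxybutanoate | C[C@H](O)CC(=O)OCC=C
F8 | step 20 | benzyl (3R)-3-{[(5R)-5-hydroxyhex-2-ynoyl]oxy}butanoate | O=C(C[C@@H](C)OC(=O)C#CC[C@@H](C)O)OCc1ccccc1
F9 | step 20 | diester ynoate: 23 esterified at the C5 hydroxyl of F8 | C[C@H](CC#CC(=O)O[C@H](C)CC(=O)OCc1ccccc1)OC(=O)C[C@@H](C)OC(=O)c1c(OCc2ccccc2)cc(OCc2ccccc2)cc1CC1(C[C@@H](C)OCc2ccccc2)SCCCS1
F10 | step 20 | cycloadduct of F9 with 18 (6-methoxy-4,6-bis(trimethylsilyloxy)cyclohexa-1,4-diene in place of ring A) | C[C@H](CC1=C(C(=O)O[C@H](C)CC(=O)OCc2ccccc2)C(OC)(O[Si](C)(C)C)C=C(O[Si](C)(C)C)C1)OC(=O)C[C@@H](C)OC(=O)c1c(OCc2ccccc2)cc(OCc2ccccc2)cc1CC1(C[C@@H](C)OCc2ccccc2)SCCCS1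
F11 | step 20 | analogue of 35 with ring A carrying C2 hydroxyl and C4 trimethylsilyloxy | C[C@H](Cc1cc(O[Si](C)(C)C)cc(O)c1C(=O)O[C@H](C)CC(=O)OCc1ccccc1)OC(=O)C[C@@H](C)OC(=O)c1c(OCc2ccccc2)cc(OCc2ccccc2)cc1CC1(C[C@@H](C)OCc2ccccc2)SCCCS1
F12 | step 20 | analogue of 35 with both ring A phenols free | C[C@H](Cc1cc(O)cc(O)c1C(=O)O[C@H](C)CC(=O)OCc1ccccc1)OC(=O)C[C@@H](C)OC(=O)c1c(OCc2ccccc2)cc(OCc2ccccc2)cc1CC1(C[C@@H](C)OCc2ccccc2)SCCCS1
F13 | step 21 | allyl (3R)-3-({2,4-bis(benzyloxy)-6-[(4R)-4-(benzyloxy)-2-oxopentyl]benzoyl}oxy)butanoate | C=CCOC(=O)C[C@@H](C)OC(=O)c1c(OCc2ccccc2)cc(OCc2ccccc2)cc1CC(=O)C[C@@H](C)OCc1ccccc1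
F14 | step 21 | (3R)-3-({2,4-bis(benzyloxy)-6-[(4R)-4-(benzyloxy)-2-oxopentyl]benzoyl}oxy)butanoic acid | OC(=O)C[C@@H](C)OC(=O)c1c(OCc2ccccc2)cc(OCc2ccccc2)cc1CC(=O)C[C@@H](C)OCc1ccccc1
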